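**Retrosynthetic overview**
1. C40 = ring C15 phosphonium salt (C1–C11) + commercial C10 dialdehyde (C12–C12') + acyclic C15 phosphonium salt (C11'–C1'), joined by two Wittig olefinations (C11=C12, then C11'=C12'); the C4 carbinol is set last by hydride reduction of the 4-ketone under control of C3.
2. Ring C15 salt: the C4–O bond is formed by a [3,3]-sigmatropic chromate-ester shift (Babler–Dauben oxidative transposition) of the tertiary alcohol made from a C6 acetylide and an (S)-4-silyloxy enone; the enone comes from (4R,6R)-actinol by Saegusa dehydrogenation.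
3. Acyclic C15 salt: C10 dienyl phosphonium salt (from (S)-glycerate acetonide via a C5 aldehyde, an enone and a vinyl carbinol) + C5 acetoxy-enal, then acetate-to-phosphonium exchange.
4. Rings: none is built; the single cyclohexene ring is bought in actinol and only dehydrogenated and transposed.

Assumption: (4R,6R)-actinol, 2,7-dimethylocta-2,4,6-trienedial and (E)-4-acetoxy-2-methylbut-2-enal are taken as purchasable carotenoid/vitamin A intermediates; carotenoid numbering (ring C1–C6, primed numbers for the acyclic half) is used in the explanations, and chain double bonds that form as E/Z mixtures are brought to all-E by the usual thermal equilibration and crystallisation.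

**Step 1**
Reactants: 1 (4R,6R)-4-hydroxy-2,2,6-trimethylcyclohexan-1-one; 2 tert-butyldimethylsilyl chloride
Product: 3 (4R,6R)-4-[(tert-butyldimethylsilyl)oxy]-2,2,6-trimethylcyclohexan-1-one
Conditions: imidazole, DMF, rt
Reagents that add atoms: tert-butyldimethylsilyl chloride, CC(C)(C)[Si](C)(C)Cl
Why: Silyl ether formation protects the carbinol (the future C3, bought in the chiral pool) against the later enolisation, acetylide and chromium steps without touching the stereocentre.

**Step 2**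
Reactants: 3 (4R,6R)-4-[(tert-butyldimethylsilyl)oxy]-2,2,6-trimethylcyclohexan-1-one
Product: 5 (4S)-4-[(tert-butyldimethylsilyl)oxy]-2,6,6-trimethylcyclohex-2-en-1-one, via TMS enol ether 4 (not isolated)
Conditions: TMSOTf, Et3N, CH2Cl2, 0 °C to rt; filter, solvent swap; Pd(OAc)2 (1.1 equiv), MeCN, rt
Reagents that add atoms: none
Why: Saegusa–Ito dehydrogenation works because the ketone has a single enolisable α-carbon (the other is quaternary), so one enol silane forms and β-hydride elimination from the palladium enolate gives the 2-methyl enone; the methyl-bearing stereocentre is deliberately destroyed and the silyloxy stereocentre is untouched.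

**Step 3**
Reactants: 6 (E)-3-methylpent-2-en-4-yn-1-ol; 2 tert-butyldimethylsilyl chloride
Product: 7 tert-butyldimethyl{[(E)-3-methylpent-2-en-4-yn-1-yl]oxy}silane
Conditions: imidazole, CH2Cl2, 0 °C to rt
Reagents that add atoms: tert-butyldimethylsilyl chloride, CC(C)(C)[Si](C)(C)Cl
Why: Silylation masks the primary allylic alcohol so the alkyne can be lithiated and the side chain survives the chromium oxidation; the E-trisubstituted bond (future C9=C10) is bought.

**Step 4**
Reactants: 7 tert-butyldimethyl{[(E)-3-methylpent-2-en-4-yn-1-yl]oxy}silane; 5 (4S)-4-[(tert-butyldimethylsilyl)oxy]-2,6,6-trimethylcyclohex-2-en-1-one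
Product: 9 (4S)-4-[(tert-butyldimethylsilyl)oxy]-1-{(E)-5-[(tert-butyldimethylsilyl)oxy]-3-methylpent-3-en-1-yn-1-yl}-2,6,6-trimethylcyclohex-2-en-1-ol (both C1 epimers), via lithium acetylide 8 (not isolated)
Conditions: n-BuLi, THF, −78 °C; then 5, −78 to −20 °C; aq. NH4Cl
Reagents that add atoms: compound 7, C#C/C(C)=C/CO[Si](C)(C)C(C)(C)C
Why: The hard lithium acetylide adds 1,2 to the hindered enone carbonyl (acetylide addition), and the epimer ratio at the new carbinol is irrelevant because that centre becomes sp2 in the next step.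

**Step 5**
Reactants: 9 (4S)-4-[(tert-butyldimethylsilyl)oxy]-1-{(E)-5-[(tert-butyldimethylsilyl)oxy]-3-methylpent-3-en-1-yn-1-yl}-2,6,6-trimethylcyclohex-2-en-1-ol; 10 pyridinium chlorochromate
Product: 13 (6S)-6-[(tert-butyldimethylsilyl)oxy]-3-{(E)-5-[(tert-butyldimethylsilyl)oxy]-3-methylpent-3-en-1-yn-1-yl}-2,4,4-trimethylcyclohex-2-en-1-one, via tertiary chlorochromate ester 11 (not isolated), via transposed secondary chlorochromate ester 12 (not isolated)
Conditions: [C5H5NH][CrO3Cl] (3 equiv), 4 Å molecular sieves, CH2Cl2, rt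
Reagents that add atoms: pyridinium chlorochromate, [O-][Cr](=O)(=O)Cl.c1cc[nH+]cc1
Why: In this Babler–Dauben oxidative transposition the chromate ester of the tertiary allylic alcohol undergoes a [3,3]-sigmatropic shift through the ring alkene (favoured over the propargylic terminus), forming the C4–O bond next to the silyloxy carbon, and the secondary chromate is then oxidised to the enone; both epimers of 9 converge and C3 is not involved.

**Step 6**
Reactants: 13 (6S)-6-[(tert-butyldimethylsilyl)oxy]-3-{(E)-5-[(tert-butyldimethylsilyl)oxy]-3-methylpent-3-en-1-yn-1-yl}-2,4,4-trimethylcyclohex-2-en-1-one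
Product: 14 (6S)-6-[(tert-butyldimethylsilyl)oxy]-3-{(1E,3E)-5-[(tert-butyldimethylsilyl)oxy]-3-methylpenta-1,3-dien-1-yl}-2,4,4-trimethylcyclohex-2-en-1-one
Conditions: Zn dust, AcOH, CH2Cl2, 0 °C to rt
Reagents that add atoms: none
Why: Dissolving-metal reduction with zinc in acetic acid reduces only the triple bond activated by conjugation with the enone (as in the industrial astaxanthin C15 route); any 7Z isomer converges to 7E in the acidic step that follows.

**Step 7**
Reactants: 14 (6S)-6-[(tert-butyldimethylsilyl)oxy]-3-{(1E,3E)-5-[(tert-butyldimethylsilyl)oxy]-3-methylpenta-1,3-dien-1-yl}-2,4,4-trimethylcyclohex-2-en-1-one; 15 triphenylphosphonium bromide (PPh3·HBr)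
Product: 17 {(2E,4E)-5-[(4S)-4-hydroxy-2,6,6-trimethyl-3-oxocyclohex-1-en-1-yl]-3-methylpenta-2,4-dien-1-yl}triphenylphosphonium bromide, via desilylated dienediol 16 (not isolated)
Conditions: PPh3·HBr (1.3 equiv), 48 % aq. HBr (cat.), MeOH, 0 °C to rt; crystallise
Reagents that add atoms: triphenylphosphonium bromide, [Br-].c1ccc(cc1)[PH+](c1ccccc1)c1ccccc1
Why: Acid methanolysis removes both silyl ethers and the primary dienylic alcohol ionises and is captured by PPh3 (SN1 allylic phosphonium salt formation), which also equilibrates the 7,8 and 9,10 bonds to E; the α-ketol is acid-stable and C3 is untouched.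

**Step 8**
Reactants: 17 {(2E,4E)-5-[(4S)-4-hydroxy-2,6,6-trimethyl-3-oxocyclohex-1-en-1-yl]-3-methylpenta-2,4-dien-1-yl}triphenylphosphonium bromide; 18 (2E,4E,6E)-2,7-dimethylocta-2,4,6-trienedial
Product: 20 (2E,4E,6E,8E,10E,12E)-13-[(4S)-4-hydroxy-2,6,6-trimethyl-3-oxocyclohex-1-en-1-yl]-2,7,11-trimethyltrideca-2,4,6,8,10,12-hexaenal, via phosphorus ylide 19 (not isolated)
Conditions: 18 (3 equiv, excess recovered), 1,2-epoxybutane/EtOH, reflux under argon
Reagents that add atoms: compound 18, O=C/C(C)=C/C=C/C=C(C)/C=O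
Why: Wittig olefination under neutral epoxide-buffered conditions avoids base-induced racemisation or air oxidation of the α-ketol, the excess dialdehyde enforces mono-condensation, and the hot medium equilibrates the new C11=C12 bond to E.

**Step 9**
Reactants: 21 methyl (4S)-2,2-dimethyl-1,3-dioxolane-4-carboxylate; 22 methylmagnesium bromide
Product: 23 2-[(4S)-2,2-dimethyl-1,3-dioxolan-4-yl]propan-2-ol
Conditions: MeMgBr (3 equiv), THF, 0 °C to rt; aq. NH4Cl
Reagents that add atoms: methylmagnesium bromide, C[Mg]Br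
Why: Double Grignard addition to the ester builds the C1' dimethylcarbinol, while the C2' stereocentre is carried over unchanged from the chiral pool.

**Step 10**
Reactants: 23 2-[(4S)-2,2-dimethyl-1,3-dioxolan-4-yl]propan-2-ol
Product: 24 [(4S)-2,2,5,5-tetramethyl-1,3-dioxolan-4-yl]methanol
Conditions: TsOH·H2O (5 mol %), acetone, rt; Et3N quench; residual 23 recycled
Reagents that add atoms: none
Why: Acid-catalysed acetonide migration (trans-ketalisation) is expected to equilibrate towards the more substituted dioxolane on the secondary/tertiary diol (gem-dimethyl effect), freeing the primary alcohol without breaking the C2'–O bond.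

**Step 11**
Reactants: 24 [(4S)-2,2,5,5-tetramethyl-1,3-dioxolan-4-yl]methanol; 25 1-(triphenyl-λ5-phosphanylidene)propan-2-one
Product: 27 (3E)-4-[(4S)-2,2,5,5-tetramethyl-1,3-dioxolan-4-yl]but-3-en-2-one, via aldehyde 26 (not isolated)
Conditions: IBX (1.5 equiv), DMSO, rt; then 25 (1.5 equiv), rt
Reagents that add atoms: compound 25, CC(=O)C=P(c1ccccc1)(c1ccccc1)c1ccccc1
Why: Tandem IBX oxidation and Wittig olefination traps the epimerisable α-alkoxy aldehyde in situ with a stabilised ylide, giving the E-enone (C3'=C4').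

**Step 12**
Reactants: 27 (3E)-4-[(4S)-2,2,5,5-tetramethyl-1,3-dioxolan-4-yl]but-3-en-2-one; 28 vinylmagnesium bromide
Product: 29 (1E)-3-methyl-1-[(4S)-2,2,5,5-tetramethyl-1,3-dioxolan-4-yl]penta-1,4-dien-3-ol (both C3 epimers)
Conditions: CH2=CHMgBr, THF, −30 to 0 °C; aq. NH4Cl
Reagents that add atoms: vinylmagnesium bromide, C=C[Mg]Br
Why: Grignard 1,2-addition to the methyl enone gives the bis-allylic tertiary carbinol, whose configuration is irrelevant because it is ionised next.

**Step 13**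
Reactants: 29 (1E)-3-methyl-1-[(4S)-2,2,5,5-tetramethyl-1,3-dioxolan-4-yl]penta-1,4-dien-3-ol; 15 triphenylphosphonium bromide (PPh3·HBr)
Product: 31 [(2E,4E,6S)-6,7-dihydroxy-3,7-dimethylocta-2,4-dien-1-yl]triphenylphosphonium bromide, via acetonide phosphonium salt 30 (not isolated)
Conditions: PPh3·HBr (1.3 equiv), MeOH, 0 °C to rt; crystallise the 2E salt
Reagents that add atoms: triphenylphosphonium bromide, [Br-].c1ccc(cc1)[PH+](c1ccccc1)c1ccccc1
Why: SN1 allylic transposition, as in vinyl-ionol chemistry, lets PPh3 capture the pentadienyl cation at its primary terminus to give the conjugated 2E salt, and the excess acid in methanol removes the acetonide; the C2'–O bond is not ionised because the adjacent carbinol disfavours a cation there.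

**Step 14**
Reactants: 31 [(2E,4E,6S)-6,7-dihydroxy-3,7-dimethylocta-2,4-dien-1-yl]triphenylphosphonium bromide; 32 (2E)-3-methyl-4-oxobut-2-en-1-yl acetate
Product: 34 (2E,4E,6E,8E,10S)-10,11-dihydroxy-3,7,11-trimethyldodeca-2,4,6,8-tetraen-1-yl acetate, via phosphorus ylide 33 (not isolated)
Conditions: 1,2-epoxybutane, CH2Cl2, 60 °C (sealed)
Reagents that add atoms: compound 32, CC(=O)OC/C=C(C)/C=O
Why: Wittig olefination of the C10 ylide with the C5 acetoxy-enal (the vitamin A acetate type of C–C coupling) forms C7'=C8' under neutral conditions that leave the acetate and the free diol alone.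

**Step 15**
Reactants: 34 (2E,4E,6E,8E,10S)-10,11-dihydroxy-3,7,11-trimethyldodeca-2,4,6,8-tetraen-1-yl acetate; 15 triphenylphosphonium bromide (PPh3·HBr)
Product: 35 [(2E,4E,6E,8E,10S)-10,11-dihydroxy-3,7,11-trimethyldodeca-2,4,6,8-tetraen-1-yl]triphenylphosphonium bromide
Conditions: PPh3·HBr (1.1 equiv), MeOH, rt; crystallise the all-E salt
Reagents that add atoms: triphenylphosphonium bromide, [Br-].c1ccc(cc1)[PH+](c1ccccc1)c1ccccc1
Why: Acid-promoted ionisation of the polyenylic acetate and capture by PPh3 (the retinyl acetate to retinyl phosphonium exchange) gives the terminal salt and equilibrates the 7',8' and 9',10' bonds to E.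

**Step 16**
Reactants: 20 (2E,4E,6E,8E,10E,12E)-13-[(4S)-4-hydroxy-2,6,6-trimethyl-3-oxocyclohex-1-en-1-yl]-2,7,11-trimethyltrideca-2,4,6,8,10,12-hexaenal; 35 [(2E,4E,6E,8E,10S)-10,11-dihydroxy-3,7,11-trimethyldodeca-2,4,6,8-tetraen-1-yl]triphenylphosphonium bromide
Product: 37 (3S,2'S)-3,1',2'-trihydroxy-3',4'-didehydro-1',2'-dihydro-β,ψ-caroten-4-one, via phosphorus ylide 36 (not isolated)
Conditions: 1,2-epoxybutane/EtOH, reflux under argon; then reflux in EtOH/heptane and crystallise the all-E isomer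
Reagents that add atoms: compound 35, [Br-].c1ccccc1[P+](c1ccccc1)(c1ccccc1)C/C=C(C)/C=C/C=C(C)/C=C/[C@H](O)C(C)(C)O
Why: The second Wittig olefination forms C11'=C12' chemoselectively at the aldehyde (the hindered ring enone does not react), and heating equilibrates the unhindered Z isomers to all-E.

**Step 17**
Reactants: 37 (3S,2'S)-3,1',2'-trihydroxy-3',4'-didehydro-1',2'-dihydro-β,ψ-caroten-4-one
Product: 38 (3S,4S,2'S)-3',4'-didehydro-1',2'-dihydro-β,ψ-carotene-3,4,1',2'-tetrol (target)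
Conditions: NaBH4, EtOH/THF, −20 to 0 °C; chromatography to remove the minor 3,4-cis diol
Reagents that add atoms: none
Why: Substrate-controlled 1,2-reduction of the ring enone by a small hydride should go by axial attack on the half-chair with the C3 oxygen equatorial, reinforced by delivery from the C3 alkoxyborohydride, placing the new C4–OH trans to C3–OH (4S).

**Compound list**
1 | (4R,6R)-4-hydroxy-2,2,6-trimethylcyclohexan-1-one (actinol) | CC1(C)C[C@H](O)C[C@@H](C)C1=O | starting material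
2 | tert-butyldimethylsilyl chloride | CC(C)(C)[Si](C)(C)Cl | starting material
3 | (4R,6R)-4-[(tert-butyldimethylsilyl)oxy]-2,2,6-trimethylcyclohexan-1-one | CC1(C)C[C@H](O[Si](C)(C)C(C)(C)C)C[C@@H](C)C1=O | intermediate
4 | tert-butyldimethyl{[(1R)-3,5,5-trimethyl-4-(trimethylsilyloxy)cyclohex-3-en-1-yl]oxy}silane | CC1=C(O[Si](C)(C)C)C(C)(C)C[C@H](O[Si](C)(C)C(C)(C)C)C1 | intermediate (not isolated)
5 | (4S)-4-[(tert-butyldimethylsilyl)oxy]-2,6,6-trimethylcyclohex-2-en-1-one | CC1=C[C@@H](O[Si](C)(C)C(C)(C)C)CC(C)(C)C1=O | intermediate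
6 | (E)-3-methylpent-2-en-4-yn-1-ol | C#C/C(C)=C/CO | starting material
7 | tert-butyldimethyl{[(E)-3-methylpent-2-en-4-yn-1-yl]oxy}silane | C#C/C(C)=C/CO[Si](C)(C)C(C)(C)C | intermediate
8 | {(E)-5-[(tert-butyldimethylsilyl)oxy]-3-methylpent-3-en-1-yn-1-yl}lithium | [Li]C#C/C(C)=C/CO[Si](C)(C)C(C)(C)C | intermediate (not isolated)
9 | (4S)-4-[(tert-butyldimethylsilyl)oxy]-1-{(E)-5-[(tert-butyldimethylsilyl)oxy]-3-methylpent-3-en-1-yn-1-yl}-2,6,6-trimethylcyclohex-2-en-1-ol (C1 epimers) | CC1=C[C@@H](O[Si](C)(C)C(C)(C)C)CC(C)(C)C1(O)C#C/C(C)=C/CO[Si](C)(C)C(C)(C)C | intermediate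
10 | pyridinium chlorochromate | [O-][Cr](=O)(=O)Cl.c1cc[nH+]cc1 | starting material
11 | chlorochromate ester of 9 at the tertiary oxygen | CC1=C[C@@H](O[Si](C)(C)C(C)(C)C)CC(C)(C)C1(O[Cr](=O)(=O)Cl)C#C/C(C)=C/CO[Si](C)(C)C(C)(C)C | intermediate (not isolated)
12 | transposed chlorochromate ester (chromate on the ring carbon next to the silyloxy carbon) | CC1=C(C#C/C(C)=C/CO[Si](C)(C)C(C)(C)C)C(C)(C)C[C@H](O[Si](C)(C)C(C)(C)C)C1O[Cr](=O)(=O)Cl | intermediate (not isolated)
13 | (6S)-6-[(tert-butyldimethylsilyl)oxy]-3-{(E)-5-[(tert-butyldimethylsilyl)oxy]-3-methylpent-3-en-1-yn-1-yl}-2,4,4-trimethylcyclohex-2-en-1-one | CC1=C(C#C/C(C)=C/CO[Si](C)(C)C(C)(C)C)C(C)(C)C[C@H](O[Si](C)(C)C(C)(C)C)C1=O | intermediate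
14 | (6S)-6-[(tert-butyldimethylsilyl)oxy]-3-{(1E,3E)-5-[(tert-butyldimethylsilyl)oxy]-3-methylpenta-1,3-dien-1-yl}-2,4,4-trimethylcyclohex-2-en-1-one | CC1=C(/C=C/C(C)=C/CO[Si](C)(C)C(C)(C)C)C(C)(C)C[C@H](O[Si](C)(C)C(C)(C)C)C1=O | intermediate
15 | triphenylphosphonium bromide (PPh3·HBr) | [Br-].c1ccc(cc1)[PH+](c1ccccc1)c1ccccc1 | starting material
16 | (6S)-6-hydroxy-3-[(1E,3E)-5-hydroxy-3-methylpenta-1,3-dien-1-yl]-2,4,4-trimethylcyclohex-2-en-1-one | CC1=C(/C=C/C(C)=C/CO)C(C)(C)C[C@H](O)C1=O | intermediate (not isolated)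
17 | {(2E,4E)-5-[(4S)-4-hydroxy-2,6,6-trimethyl-3-oxocyclohex-1-en-1-yl]-3-methylpenta-2,4-dien-1-yl}triphenylphosphonium bromide | CC1=C(/C=C/C(C)=C/C[P+](c2ccccc2)(c2ccccc2)c2ccccc2)C(C)(C)C[C@H](O)C1=O.[Br-] | intermediate
18 | (2E,4E,6E)-2,7-dimethylocta-2,4,6-trienedial | O=C/C(C)=C/C=C/C=C(C)/C=O | starting material
19 | ylide of 17 | CC1=C(/C=C/C(C)=C/C=P(c2ccccc2)(c2ccccc2)c2ccccc2)C(C)(C)C[C@H](O)C1=O | intermediate (not isolated)
20 | (2E,4E,6E,8E,10E,12E)-13-[(4S)-4-hydroxy-2,6,6-trimethyl-3-oxocyclohex-1-en-1-yl]-2,7,11-trimethyltrideca-2,4,6,8,10,12-hexaenal [(3S)-3-hydroxy-4-oxo-12'-apo-β-caroten-12'-al] | CC1=C(/C=C/C(C)=C/C=C/C(C)=C/C=C/C=C(C)/C=O)C(C)(C)C[C@H](O)C1=O | intermediate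
21 | methyl (4S)-2,2-dimethyl-1,3-dioxolane-4-carboxylate | COC(=O)[C@@H]1COC(C)(C)O1 | starting material
22 | methylmagnesium bromide | C[Mg]Br | starting material
23 | 2-[(4S)-2,2-dimethyl-1,3-dioxolan-4-yl]propan-2-ol | CC(C)(O)[C@@H]1COC(C)(C)O1 | intermediate
24 | [(4S)-2,2,5,5-tetramethyl-1,3-dioxolan-4-yl]methanol | OC[C@@H]1OC(C)(C)OC1(C)C | intermediate
25 | 1-(triphenyl-λ5-phosphanylidene)propan-2-one | CC(=O)C=P(c1ccccc1)(c1ccccc1)c1ccccc1 | starting material
26 | (4R)-2,2,5,5-tetramethyl-1,3-dioxolane-4-carbaldehyde | O=C[C@@H]1OC(C)(C)OC1(C)C | intermediate (not isolated)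
27 | (3E)-4-[(4S)-2,2,5,5-tetramethyl-1,3-dioxolan-4-yl]but-3-en-2-one | CC(=O)/C=C/[C@@H]1OC(C)(C)OC1(C)C | intermediate
28 | vinylmagnesium bromide | C=C[Mg]Br | starting material
29 | (1E)-3-methyl-1-[(4S)-2,2,5,5-tetramethyl-1,3-dioxolan-4-yl]penta-1,4-dien-3-ol (C3 epimers) | C=CC(C)(O)/C=C/[C@@H]1OC(C)(C)OC1(C)C | intermediate
30 | {(2E,4E)-3-methyl-5-[(4S)-2,2,5,5-tetramethyl-1,3-dioxolan-4-yl]penta-2,4-dien-1-yl}triphenylphosphonium bromide | [Br-].c1ccccc1[P+](c1ccccc1)(c1ccccc1)C/C=C(C)/C=C/[C@@H]1OC(C)(C)OC1(C)C | intermediate (not isolated)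
31 | [(2E,4E,6S)-6,7-dihydroxy-3,7-dimethylocta-2,4-dien-1-yl]triphenylphosphonium bromide | [Br-].c1ccccc1[P+](c1ccccc1)(c1ccccc1)C/C=C(C)/C=C/[C@H](O)C(C)(C)O | intermediate
32 | (2E)-3-methyl-4-oxobut-2-en-1-yl acetate [(E)-4-acetoxy-2-methylbut-2-enal] | CC(=O)OC/C=C(C)/C=O | starting material
33 | ylide of 31 | c1ccccc1P(c1ccccc1)(c1ccccc1)=C/C=C(C)/C=C/[C@H](O)C(C)(C)O | intermediate (not isolated)
34 | (2E,4E,6E,8E,10S)-10,11-dihydroxy-3,7,11-trimethyldodeca-2,4,6,8-tetraen-1-yl acetate | CC(=O)OC/C=C(C)/C=C/C=C(C)/C=C/[C@H](O)C(C)(C)O | intermediate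
35 | [(2E,4E,6E,8E,10S)-10,11-dihydroxy-3,7,11-trimethyldodeca-2,4,6,8-tetraen-1-yl]triphenylphosphonium bromide | [Br-].c1ccccc1[P+](c1ccccc1)(c1ccccc1)C/C=C(C)/C=C/C=C(C)/C=C/[C@H](O)C(C)(C)O | intermediate
36 | ylide of 35 | c1ccccc1P(c1ccccc1)(c1ccccc1)=C/C=C(C)/C=C/C=C(C)/C=C/[C@H](O)C(C)(C)O | intermediate (not isolated)
37 | (3S,2'S)-3,1',2'-trihydroxy-3',4'-didehydro-1',2'-dihydro-β,ψ-caroten-4-one [(3S,2'S)-2'-hydroxyflexixanthin] | CC1=C(/C=C/C(C)=C/C=C/C(C)=C/C=C/C=C(C)/C=C/C=C(C)/C=C/C=C(C)/C=C/[C@H](O)C(C)(C)O)C(C)(C)C[C@H](O)C1=O | intermediate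
38 | (3S,4S,2'S)-3',4'-didehydro-1',2'-dihydro-β,ψ-carotene-3,4,1',2'-tetrol (CNP0343898.2) | CC1=C(/C=C/C(C)=C/C=C/C(C)=C/C=C/C=C(C)/C=C/C=C(C)/C=C/C=C(C)/C=C/[C@H](O)C(C)(C)O)C(C)(C)C[C@H](O)[C@H]1O | target

**Totals**
Total step count: 17. Longest linear sequence: 9 steps (steps 9–17 from the glycerate ester; the ring line 1, 2, 4, 5, 6, 7, 8, 16, 17 is equally long).

**Three steps most likely to fail, with fallbacks**

Step 5 (oxidative [3,3] transposition on a hindered, propargylic tertiary alcohol). The fallback separates transposition from oxidation. It sets out from 9: catalytic Ph3SiOReO3 in Et2O at 0 °C effects a non-oxidative 1,3-hydroxyl shift, driven by conjugation with the enyne, to the secondary allylic alcohol (6S)-6-[(tert-butyldimethylsilyl)oxy]-3-{(E)-5-[(tert-butyldimethylsilyl)oxy]-3-methylpent-3-en-1-yn-1-yl}-2,4,4-trimethylcyclohex-2-en-1-ol F1 as an epimer mixture. MnO2 in CH2Cl2 then oxidises it, and the route is rejoined at 13.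

Step 13 (cationic phosphonium formation with concurrent acetonide loss; risk of 2Z salt and of damage at the allylic C2' carbinol). The fallback fixes the trisubstituted double bond by olefination and installs phosphorus by SN2 chemistry. It sets out from 24: oxidation to 26 as in step 11, then Horner–Wadsworth–Emmons reaction with triethyl 3-methyl-4-phosphonocrotonate (LiN(SiMe3)2, THF, −78 °C) gives ethyl (2E,4E)-3-methyl-5-[(4S)-2,2,5,5-tetramethyl-1,3-dioxolan-4-yl]penta-2,4-dienoate F2. Reduction with i-Bu2AlH gives (2E,4E)-3-methyl-5-[(4S)-2,2,5,5-tetramethyl-1,3-dioxolan-4-yl]penta-2,4-dien-1-ol F3, and CBr4/PPh3 gives (4S)-4-[(1E,3E)-5-bromo-3-methylpenta-1,3-dien-1-yl]-2,2,5,5-tetramethyl-1,3-dioxolane F4. PPh3 in EtOAc converts F4 into the isolated salt 30; brief methanolysis with catalytic acid, now on an electron-poor phosphonium salt, removes the acetonide, and the route is rejoined at 31.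

Step 17 (diastereoselectivity of the last-step ketone reduction and separation of C40 diol epimers). The fallback sets C4 at the crystalline C15 stage and carries the free trans-diol through both olefinations, which are neutral. It sets out from 17: NaBH4/CeCl3·7H2O in MeOH at −40 °C gives {(2E,4E)-5-[(3S,4S)-3,4-dihydroxy-2,6,6-trimethylcyclohex-1-en-1-yl]-3-methylpenta-2,4-dien-1-yl}triphenylphosphonium bromide F5, which is recrystallised free of the cis epimer. Wittig reaction with excess 18 (1,2-epoxybutane/EtOH) gives (2E,4E,6E,8E,10E,12E)-13-[(3S,4S)-3,4-dihydroxy-2,6,6-trimethylcyclohex-1-en-1-yl]-2,7,11-trimethyltrideca-2,4,6,8,10,12-hexaenal F6, and a second Wittig reaction with 35 under the conditions of step 16 rejoins the route at 38.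

**Further compounds**
F1 | step 5 | (6S)-6-[(tert-butyldimethylsilyl)oxy]-3-{(E)-5-[(tert-butyldimethylsilyl)oxy]-3-methylpent-3-en-1-yn-1-yl}-2,4,4-trimethylcyclohex-2-en-1-ol | CC1=C(C#C/C(C)=C/CO[Si](C)(C)C(C)(C)C)C(C)(C)C[C@H](O[Si](C)(C)C(C)(C)C)C1O
F2 | step 13 | ethyl (2E,4E)-3-methyl-5-[(4S)-2,2,5,5-tetramethyl-1,3-dioxolan-4-yl]penta-2,4-dienoate | CCOC(=O)/C=C(C)/C=C/[C@@H]1OC(C)(C)OC1(C)C
F3 | step 13 | (2E,4E)-3-methyl-5-[(4S)-2,2,5,5-tetramethyl-1,3-dioxolan-4-yl]penta-2,4-dien-1-ol | OC/C=C(C)/C=C/[C@@H]1OC(C)(C)OC1(C)C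
F4 | step 13 | (4S)-4-[(1E,3E)-5-bromo-3-methylpenta-1,3-dien-1-yl]-2,2,5,5-tetramethyl-1,3-dioxolane | BrC/C=C(C)/C=C/[C@@H]1OC(C)(C)OC1(C)C
F5 | step 17 | {(2E,4E)-5-[(3S,4S)-3,4-dihydroxy-2,6,6-trimethylcyclohex-1-en-1-yl]-3-methylpenta-2,4-dien-1-yl}triphenylphosphonium bromide | CC1=C(/C=C/C(C)=C/C[P+](c2ccccc2)(c2ccccc2)c2ccccc2)C(C)(C)C[C@H](O)[C@H]1O.[Br-]
F6 | step 17 | (2E,4E,6E,8E,10E,12E)-13-[(3S,4S)-3,4-dihydroxy-2,6,6-trimethylcyclohex-1-en-1-yl]-2,7,11-trimethyltrideca-2,4,6,8,10,12-hexaenal | CC1=C(/C=C/C(C)=C/C=C/C(C)=C/C=C/C=C(C)/C=O)C(C)(C)C[C@H](O)[C@H]1O
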